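Retrosynthesis: cut first the amide C–N bond between the glyoxylyl carbon and the aminopropyl nitrogen of the spermidine chain. Then trace the glyoxylic acid back to a C3 acetyl group, and cut last the C5–C6 bond of the indole benzene ring.
Enabling feature: in the benzene ring C6 bears Br and its neighbour C5 bears only H. C5 can therefore come from a vinyl CH2 on pyrrole C4 (future C3a) and C6 from a CBr2 terminus on pyrrole C5 (future C7a); one Br leaves with a C5 hydrogen and the other stays on C6.
Forward, ring 1: the pyrrole is built first (Wittig dienone, then Van Leusen annulation). Its free α-carbon next to the vinyl group is formylated, N is tosylated, and the aldehyde is turned into the dibromoalkene.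
Forward, ring 2 and chain: the benzene ring is closed onto the pyrrole by thermal 6π electrocyclisation with loss of HBr. Acetyl-to-glyoxylic-acid oxidation, coupling with the di-Boc triamine and acidolysis then complete the chain.
Stereochemistry: the target has no stereocentre and no stereogenic double bond, and the E geometry of the dienone disappears in the pyrrole synthesis, so nothing has to be controlled.

Key step: step 6

Assumption: the di-Boc triamine used in step 8 is taken as purchasable (sold as N1,N5-bis-Boc-spermidine), and the target is delivered as the free base drawn in its SMILES string.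

Step 1
Reactants: 1 acrolein; 2 1-(triphenylphosphoranylidene)propan-2-one
Product: 3 (E)-hexa-3,5-dien-2-one
Conditions: CH2Cl2, hydroquinone (trace), 0 °C → rt; short-path distillation, used at once
Reagents that add atoms: none
Why: The Wittig olefination with a ketone-stabilised ylide attacks only the aldehyde carbon, should give the E-enone, and runs under neutral conditions that spare the polymerisable diene.

Step 2
Reactants: 3 (E)-hexa-3,5-dien-2-one; 4 TosMIC (4-toluenesulfonylmethyl isocyanide)
Product: 5 1-(4-vinyl-1H-pyrrol-3-yl)ethanone
Conditions: NaH (1.2 equiv), Et2O/DMSO, 0 °C → rt, solution of 3 and 4 added dropwise to the base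
Reagents that add atoms: none
Why: In the Van Leusen pyrrole synthesis the TosMIC anion adds to the β-carbon of the enone, the enolate carbon closes 5-endo-dig on the isocyanide carbon, and loss of toluenesulfinate with tautomerisation gives the 3-acyl-4-alkenylpyrrole known from α,β,γ,δ-unsaturated ketones, since the reversible 1,6-adduct could close only through the less nucleophilic γ-carbon of a dienolate.

Step 3
Reactants: 5 1-(4-vinyl-1H-pyrrol-3-yl)ethanone
Product: 7 4-acetyl-3-vinyl-1H-pyrrole-2-carbaldehyde, via iminium chloride 6 (not isolated)
Conditions: (chloromethylene)dimethyliminium chloride (1.05 equiv), DMF/CH2Cl2, −10 °C → rt; then aq NaOAc, rt → 40 °C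
Reagents that add atoms: (chloromethylene)dimethyliminium chloride, C[N+](C)=CCl.[Cl-]; water, O
Why: In this Vilsmeier–Haack formylation the α-carbon next to the vinyl group should react because its σ-complex keeps positive charge off the acetyl-bearing carbon, one weighed equivalent of the salt at low temperature leaves the methyl ketone alone (as with other 3-acetylpyrroles), and the iminium group once attached deactivates ring and vinyl group against a second attack.

Step 4
Reactants: 7 4-acetyl-3-vinyl-1H-pyrrole-2-carbaldehyde
Product: 8 4-acetyl-1-tosyl-3-vinylpyrrole-2-carbaldehyde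
Conditions: NaH (1.05 equiv), THF, 0 °C; then TsCl, 0 °C → rt
Reagents that add atoms: 4-toluenesulfonyl chloride, Cc1ccc(cc1)S(=O)(=O)Cl
Why: N-Sulfonylation through the sodium pyrrolide is fast because two acyl groups make the N–H far more acidic than the methyl ketone, which the single equivalent of base therefore does not enolise.

Step 5
Reactants: 8 4-acetyl-1-tosyl-3-vinylpyrrole-2-carbaldehyde
Product: 9 1-[5-(2,2-dibromovinyl)-1-tosyl-4-vinylpyrrol-3-yl]ethanone
Conditions: CBr4, PPh3, Zn dust, CH2Cl2, rt (pre-mixed); then 8, 0 °C → rt
Reagents that add atoms: carbon tetrabromide, BrC(Br)(Br)Br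
Why: In the Ramirez dibromo-olefination (first half of the Corey–Fuchs sequence) Ph3P=CBr2 takes aldehydes at 0 °C but not aryl methyl ketones, and forming it with Zn dust avoids Ph3PBr2 and the HBr that could add to the vinyl group.

Step 6
Reactants: 9 1-[5-(2,2-dibromovinyl)-1-tosyl-4-vinylpyrrol-3-yl]ethanone
Product: 11 1-(6-bromo-1-tosylindol-3-yl)ethanone, via gem-dibromo dihydroindole 10 (not isolated)
Conditions: 2,6-lutidine (2 equiv), BHT (cat.), degassed o-dichlorobenzene (0.01 M), 180 °C, sealed vessel, argon, dark
Reagents that add atoms: none
Why: Proposed new method: in the rotamer that turns the CBr2 carbon away from the bulky N-tosyl group and toward the vinyl group, the triene CH2=CH–C4=C5–CH=CBr2 should undergo a thermally allowed six-electron electrocyclisation that joins the vinyl CH2 to the CBr2 carbon (indole C5–C6) and gives the non-aromatic dibromide 10. In 10 a C6–Br bond is allylic and aligned through C7=C7a with nitrogen, so it ionises easily, and loss of a C5 proton expels HBr, which creates the benzene ring, restores the pyrrole sextet and drains the unfavourable pre-equilibrium without any oxidant. The closest known reaction type is the thermal electrocyclisation of 2,3-dialkenylpyrroles and 2,3-divinylindoles followed by dehydrogenation, together with the eliminative aromatisation of trienes that carry one leaving group at a terminus, whereas a gem-dibromo terminus that gives up one halogen and keeps the other has not been shown. The one ring formed, the six-membered carbocycle, closes in the disrotatory 6π mode, and because C5 (CH2) and C6 (CBr2) of 10 are not stereogenic and both become sp2, no stereocentre has to be controlled. The site of the halogen needs no control either, since the dibromomethylene carbon lies two bonds from the pyrrole α-carbon that becomes C7a and so maps onto C6, and after one HBr has left no further eliminable H/Br pair remains. Chemoselectivity rests on 2,6-lutidine, which binds HBr but is too weak and too hindered to dehydrobrominate the dibromoalkene or attack the sulfonamide, on high dilution and BHT against cycloaddition and radical polymerisation of the vinylpyrrole, and on the sulfonyl and acetyl acceptors, which draw the nitrogen lone pair out of the ring so that C4=C5 behaves more like an isolated alkene; the bromine that points into the triene raises the barrier, hence the high temperature.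

Step 7
Reactants: 11 1-(6-bromo-1-tosylindol-3-yl)ethanone
Product: 13 2-(6-bromo-1H-indol-3-yl)-2-oxoacetic acid, via N-tosyl glyoxylic acid 12 (not isolated)
Conditions: SeO2 (2 equiv), pyridine, 100 °C; filter (Celite), concentrate; then 2 M aq NaOH, THF, rt; aq HCl to pH 2
Reagents that add atoms: selenium dioxide, O=[Se]=O
Why: The Riley-type SeO2 oxidation of an aryl methyl ketone in pyridine runs through the glyoxal to the arylglyoxylic acid, and the N-sulfonyl group of a 3-acylindole, whose indolide is a good leaving group, is hydrolysed by aqueous hydroxide during the basic extraction, while the aryl bromide is inert to both stages.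

Step 8
Reactants: 13 2-(6-bromo-1H-indol-3-yl)-2-oxoacetic acid; 14 tert-butyl N-(3-aminopropyl)-N-[4-(tert-butoxycarbonylamino)butyl]carbamate
Product: 16 di-Boc-didemnidine B (tert-butyl N-[3-[[2-(6-bromo-1H-indol-3-yl)-2-oxoacetyl]amino]propyl]-N-[4-(tert-butoxycarbonylamino)butyl]carbamate), via benzotriazolyl ester 15 (not isolated)
Conditions: DIC, HOBt, DMF, 0 °C → rt
Reagents that add atoms: none
Why: In this carbodiimide/HOBt amide coupling only the primary amine of 14 is free, α-keto acids couple cleanly through their benzotriazolyl esters, and neither the weakly nucleophilic indole N–H nor the vinylogous-amide ketone competes.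

Step 9
Reactants: 16 di-Boc-didemnidine B
Product: 18 didemnidine B, via dihydrochloride 17 (not isolated)
Conditions: 4 M HCl in 1,4-dioxane, CH2Cl2, 0 °C → rt; then cold 1 M aq NaOH, extraction (CH2Cl2/i-PrOH)
Reagents that add atoms: none
Why: Acidolysis of both tert-butyl carbamates leaves the glyoxylamide and the aryl bromide untouched because the acyl-deactivated indole does not capture tert-butyl cations, and brief treatment with cold dilute base releases the free triamine.

Compound list
1 | acrolein (prop-2-enal) | C=CC=O | starting material
2 | 1-(triphenylphosphoranylidene)propan-2-one | CC(=O)C=P(c1ccccc1)(c1ccccc1)c1ccccc1 | starting material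
3 | (E)-hexa-3,5-dien-2-one | CC(=O)/C=C/C=C | intermediate
4 | TosMIC (4-toluenesulfonylmethyl isocyanide) | [C-]#[N+]CS(=O)(=O)c1ccc(C)cc1 | starting material
5 | 1-(4-vinyl-1H-pyrrol-3-yl)ethanone | CC(=O)c1c[nH]cc1C=C | intermediate
6 | N-[(4-acetyl-3-vinyl-1H-pyrrol-2-yl)methylidene]-N-methylmethanaminium chloride | CC(=O)c1c[nH]c(C=[N+](C)C)c1C=C.[Cl-] | intermediate
7 | 4-acetyl-3-vinyl-1H-pyrrole-2-carbaldehyde | CC(=O)c1c[nH]c(C=O)c1C=C | intermediate
8 | 4-acetyl-1-tosyl-3-vinylpyrrole-2-carbaldehyde | CC(=O)c1cn(S(=O)(=O)c2ccc(C)cc2)c(C=O)c1C=C | intermediate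
9 | 1-[5-(2,2-dibromovinyl)-1-tosyl-4-vinylpyrrol-3-yl]ethanone | CC(=O)c1cn(S(=O)(=O)c2ccc(C)cc2)c(C=C(Br)Br)c1C=C | intermediate
10 | 1-(6,6-dibromo-1-tosyl-5,6-dihydroindol-3-yl)ethanone (double bonds C2=C3, C3a=C4, C7=C7a) | CC(=O)C1=CN(S(=O)(=O)c3ccc(C)cc3)C2=CC(Br)(Br)CC=C12 | intermediate
11 | 1-(6-bromo-1-tosylindol-3-yl)ethanone | CC(=O)c1cn(S(=O)(=O)c3ccc(C)cc3)c2cc(Br)ccc12 | intermediate
12 | 2-(6-bromo-1-tosylindol-3-yl)-2-oxoacetic acid | OC(=O)C(=O)c1cn(S(=O)(=O)c3ccc(C)cc3)c2cc(Br)ccc12 | intermediate
13 | 2-(6-bromo-1H-indol-3-yl)-2-oxoacetic acid | OC(=O)C(=O)c1c[nH]c2cc(Br)ccc12 | intermediate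
14 | tert-butyl N-(3-aminopropyl)-N-[4-(tert-butoxycarbonylamino)butyl]carbamate | NCCCN(CCCCNC(=O)OC(C)(C)C)C(=O)OC(C)(C)C | starting material
15 | benzotriazol-1-yl 2-(6-bromo-1H-indol-3-yl)-2-oxoacetate | O=C(On1nnc2ccccc12)C(=O)c1c[nH]c2cc(Br)ccc12 | intermediate
16 | di-Boc-didemnidine B | CC(C)(C)OC(=O)NCCCCN(CCCNC(=O)C(=O)c1c[nH]c2cc(Br)ccc12)C(=O)OC(C)(C)C | intermediate
17 | didemnidine B dihydrochloride | NCCCCNCCCNC(=O)C(=O)c1c[nH]c2cc(Br)ccc12.Cl.Cl | intermediate
18 | didemnidine B | NCCCCNCCCNC(=O)C(=O)c1c[nH]c2cc(Br)ccc12 | target

Total step count: 9. Longest linear sequence: 9 steps (1 → 18); the triamine 14 enters as a purchased fragment in step 8.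

Steps most likely to fail

Step 6. The closure may stall. The bromine that points into the triene is pressed against the vinyl CH2 in the disrotatory transition state, and the pyrrole sextet has to be given up at the same time. At the temperature then needed, cycloaddition between two vinylpyrrole units, radical polymerisation and C–Br homolysis could overtake ring closure. The fallback replaces the pericyclic closure by π-acid catalysis while still forming C5–C6. It sets out from 9, which is dehydrobrominated with DBU in MeCN at rt, a standard conversion of 1,1-dibromoalkenes, to 1-[5-(bromoethynyl)-1-tosyl-4-vinylpyrrol-3-yl]ethanone F1. InCl3 (10 mol %) in toluene at 80 °C should then trigger the 6-endo-dig cycloisomerisation known for ortho-alkenyl and ortho-aryl haloalkynes. The vinyl CH2 attacks the bromine-bearing alkyne carbon and the halogen stays on that carbon. Proton loss with protodemetalation gives 11, where the route is rejoined.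

Step 2. The TosMIC anion may add to the unsubstituted terminus of the dienone (1,6-mode), so that ring closure takes place across the terminal double bond, and the base may polymerise 3. The fallback makes the vinyl group after the pyrrole, so that no dienone is needed. It sets out from ylide 2, which is condensed with commercial 2,2-dimethoxyacetaldehyde (CH2Cl2, rt) to (E)-5,5-dimethoxypent-3-en-2-one F2. Van Leusen reaction with 4 (NaH, Et2O/DMSO) can then follow only the 1,4-mode and should give 1-[4-(dimethoxymethyl)-1H-pyrrol-3-yl]ethanone F3. Dilute aq HCl in THF releases 4-acetyl-1H-pyrrole-3-carbaldehyde F4. Wittig methylenation follows with Ph3P=CH2 (two equivalents, from methyltriphenylphosphonium bromide and KN(SiMe3)2, the first consumed by the N–H; THF, −78 → 0 °C). It takes the aldehyde in preference to the methyl ketone and returns to the route at 5.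

Step 3. The chloroiminium ion may attack the vinyl terminus instead of the ring α-carbon, or the liberated HCl may start cationic oligomerisation of the vinylpyrrole. The fallback carries the vinyl group in masked form through all electrophilic steps.
- It sets out from acrolein 1, to which thiophenol is added (cat. Et3N, CH2Cl2, 0 °C) to give 3-(phenylsulfanyl)propanal F5.
- Wittig reaction with 2 gives (E)-6-(phenylsulfanyl)hex-3-en-2-one F6.
- Van Leusen reaction with 4 gives 1-{4-[2-(phenylsulfanyl)ethyl]-1H-pyrrol-3-yl}ethanone F7.
- Vilsmeier–Haack formylation under the conditions of step 3 gives 4-acetyl-3-[2-(phenylsulfanyl)ethyl]-1H-pyrrole-2-carbaldehyde F8.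
- NaH/TsCl gives 4-acetyl-3-[2-(phenylsulfanyl)ethyl]-1-tosylpyrrole-2-carbaldehyde F9.
- mCPBA (1 equiv, CH2Cl2, −78 °C) gives 4-acetyl-3-[2-(phenylsulfinyl)ethyl]-1-tosylpyrrole-2-carbaldehyde F10.
- Thermal syn-elimination of the sulfoxide in refluxing toluene over CaCO3, the masked-vinyl tactic of pyrrole pigment chemistry, unveils the vinyl group and returns to the route at 8.

Further compounds
F1 | step 6 | 1-[5-(bromoethynyl)-1-tosyl-4-vinylpyrrol-3-yl]ethanone | CC(=O)c1cn(S(=O)(=O)c2ccc(C)cc2)c(C#CBr)c1C=C
F2 | step 2 | (E)-5,5-dimethoxypent-3-en-2-one | CC(=O)/C=C/C(OC)OC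
F3 | step 2 | 1-[4-(dimethoxymethyl)-1H-pyrrol-3-yl]ethanone | CC(=O)c1c[nH]cc1C(OC)OC
F4 | step 2 | 4-acetyl-1H-pyrrole-3-carbaldehyde | CC(=O)c1c[nH]cc1C=O
F5 | step 3 | 3-(phenylsulfanyl)propanal | O=CCCSc1ccccc1
F6 | step 3 | (E)-6-(phenylsulfanyl)hex-3-en-2-one | CC(=O)/C=C/CCSc1ccccc1
F7 | step 3 | 1-{4-[2-(phenylsulfanyl)ethyl]-1H-pyrrol-3-yl}ethanone | CC(=O)c1c[nH]cc1CCSc1ccccc1
F8 | step 3 | 4-acetyl-3-[2-(phenylsulfanyl)ethyl]-1H-pyrrole-2-carbaldehyde | CC(=O)c1c[nH]c(C=O)c1CCSc1ccccc1
F9 | step 3 | 4-acetyl-3-[2-(phenylsulfanyl)ethyl]-1-tosylpyrrole-2-carbaldehyde | CC(=O)c1cn(S(=O)(=O)c2ccc(C)cc2)c(C=O)c1CCSc1ccccc1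
F10 | step 3 | 4-acetyl-3-[2-(phenylsulfinyl)ethyl]-1-tosylpyrrole-2-carbaldehyde (racemic at sulfur) | CC(=O)c1cn(S(=O)(=O)c2ccc(C)cc2)c(C=O)c1CCS(=O)c1ccccc1
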